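## Retrosynthetic overview

1. The target comes from a (2R,3R)-3-hydroxyflavanone (ring B phenols as benzyl ethers) by O-methylation of the 3-OH and hydrogenolysis.
2. Key disconnection (C2–C3): the flavanonol comes from a seven-membered cyclic acetal, a 2-aryl-1,3-benzodioxepin-5(4H)-one, by an acid-catalysed 1,2-shift of the acetal carbon from oxygen to the ketone α-carbon. This ring contraction (7 to 6) closes ring C and sets both stereocentres.
3. The acetal comes from the ring A α-hydroxy ketone and the ring B aldehyde.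
4. The α-hydroxy ketone comes from 3,4,5-trimethoxyphenol and acetoxyacetyl chloride; the phenol comes from Baeyer–Villiger oxidation of 3,4,5-trimethoxybenzaldehyde.
5. Both arenes come from p-cresol through 3,5-dibromo-4-hydroxybenzaldehyde. Rings A and B are present from the start; ring C is made last, first as the seven-membered acetal, then contracted to the pyranone.

The enantiomer of the acid catalyst of step 7 that gives the (2R,3R) product is chosen by trial.

## Route

Step 1
Reactants: 1 p-cresol (4-methylphenol)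
Product: 4 3,5-dibromo-4-hydroxybenzaldehyde, via 2,6-dibromo-4-methylphenol 2 (not isolated), via 2,6-dibromo-4-(dibromomethyl)phenol 3 (not isolated)
Conditions: Br2 (2 equiv), o-C6H4Cl2, 35 °C; Br2 (2 equiv), 150 °C; H2O, 100 °C
Reagents that add atoms: bromine (BrBr); water (O)
Why: Electrophilic bromination goes to the two positions ortho to OH, hot radical bromination then takes the methyl group to the dibromomethyl stage and hydrolysis gives the aldehyde (side-chain halogenation/hydrolysis, the technical p-cresol route); no stereocentre.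

Step 2
Reactants: 4 3,5-dibromo-4-hydroxybenzaldehyde
Product: 6 3,4,5-trimethoxybenzaldehyde, via sodium 4-formyl-2,6-dimethoxyphenolate 5 (not isolated)
Conditions: NaOMe, CuCl (5 mol%), DMF–MeOH, 115 °C; then Me2SO4, 60 °C
Reagents that add atoms: sodium methoxide ([Na+].[O-]C); dimethyl sulfate (COS(=O)(=O)OC)
Why: Copper-catalysed Ullmann-type methoxylation of the ortho-bromophenolate is followed by Williamson O-methylation of the phenolate in the same pot (the technical syringaldehyde/trimethoxybenzaldehyde process); no stereocentre.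

Step 3
Reactants: 6 3,4,5-trimethoxybenzaldehyde
Product: 8 3,4,5-trimethoxyphenol, via 3,4,5-trimethoxyphenyl formate 7 (not isolated)
Conditions: mCPBA, CH2Cl2, 0 °C to rt; then K2CO3 (cat.), MeOH, rt
Reagents that add atoms: 3-chloroperoxybenzoic acid (OOC(=O)c1cccc(Cl)c1)
Why: Baeyer–Villiger (Dakin-type) oxidation, in which the electron-rich aryl group migrates to oxygen in the Criegee adduct, followed by methanolysis of the aryl formate; no stereocentre.

Step 4
Reactants: 8 3,4,5-trimethoxyphenol; 9 acetoxyacetyl chloride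
Product: 12 2-hydroxy-1-(2-hydroxy-4,5,6-trimethoxyphenyl)ethan-1-one, via 3,4,5-trimethoxyphenyl acetoxyacetate 10 (not isolated), via 2-(2-hydroxy-4,5,6-trimethoxyphenyl)-2-oxoethyl acetate 11 (not isolated)
Conditions: Sc(OTf)3 (10 mol%), PhMe–MeNO2, 100 °C; then MeOH, 65 °C
Reagents that add atoms: none
Why: O-acylation followed by Lewis acid-catalysed Fries rearrangement can only reach the two equivalent positions ortho to OH because the para position carries OMe, and Sc(OTf)3 in methanol then transesterifies the acetate; no stereocentre.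

Step 5
Reactants: 4 3,5-dibromo-4-hydroxybenzaldehyde
Product: 14 3,5-bis(benzyloxy)-4-methoxybenzaldehyde, via cesium 2,6-bis(benzyloxy)-4-formylphenolate 13 (not isolated)
Conditions: BnOH, CuI (10 mol%), 3,4,7,8-tetramethyl-1,10-phenanthroline (20 mol%), Cs2CO3, PhMe, 110 °C; then MeI, DMF, 40 °C
Reagents that add atoms: benzyl alcohol (OCc1ccccc1); iodomethane (CI)
Why: Copper-catalysed Ullmann C–O coupling with benzyl alcohol is run on the phenolate, whose para-oxido group deactivates the aldehyde toward hydride transfer from the alkoxide as in step 2, and the cesium phenolate is then methylated (Williamson); no stereocentre.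

Step 6
Reactants: 12 2-hydroxy-1-(2-hydroxy-4,5,6-trimethoxyphenyl)ethan-1-one; 14 3,5-bis(benzyloxy)-4-methoxybenzaldehyde
Product: 15 rac-2-[3,5-bis(benzyloxy)-4-methoxyphenyl]-6,7,8-trimethoxy-1,3-benzodioxepin-5(4H)-one (seven-membered acetal: aryl–O1–C2H(Ar)–O3–C4H2–C5(=O)–aryl)
Conditions: PPTS (10 mol%), PhMe, 4 Å MS, 80 °C
Reagents that add atoms: none
Why: Acid-catalysed acetalisation driven by water removal, with the ortho-acyl group holding the phenol and the primary alcohol in place for seven-membered ring closure; the acetal carbon forms racemic, which is harmless because step 7 erases and resets it.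

Step 7
Reactants: 15 rac-2-[3,5-bis(benzyloxy)-4-methoxyphenyl]-6,7,8-trimethoxy-1,3-benzodioxepin-5(4H)-one
Product: 16 (2R,3R)-2-[3,5-bis(benzyloxy)-4-methoxyphenyl]-3-hydroxy-5,6,7-trimethoxychroman-4-one (2,3-trans)
Conditions: 3,3'-bis(2,4,6-triisopropylphenyl)-1,1'-binaphthyl-2,2'-diyl N-triflylphosphoramide (5 mol%, one enantiomer, whichever gives 16), PhMe, 5 Å MS, 0 °C to rt
Reagents that add atoms: none
Why: Proposed new method: a chiral Brønsted acid-catalysed, stereoconvergent 1,2-shift of the acetal carbon C2 from O3 to C4 (benzodioxepinone numbering; an ionic Wittig-type O-to-C rearrangement) contracts the seven-membered acetal to the six-membered pyranone. The acid ionises the C2–O3 bond to an aryloxy-stabilised benzylic oxocarbenium ion paired with the chiral phosphoramidate, the freed α-hydroxy ketone enolises under the same bifunctional acid, and the enol carbon closes onto the oxocarbenium carbon in a 6-endo aldol/Prins-type step; ionisation of the other C–O bond is reversible and cannot lead to a ring. The racemic acetal centre is erased on ionisation, the counter-anion hydrogen-bonded to the enol selects the face of the oxocarbenium ion and so sets C2 (R), and C3 is set trans (R) by chair-like closure with both substituents equatorial and by acid-mediated equilibration through the enol. The closest known reactions are the chiral phosphoric acid-catalysed aza-Petasis–Ferrier 1,3-O-to-C rearrangement, the anionic acetal [1,2]-Wittig rearrangement and Brønsted acid-catalysed additions of enols to oxocarbenium ions; none has been run as a 1,2-shift ring contraction to a flavanonol.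

Step 8
Reactants: 16 (2R,3R)-2-[3,5-bis(benzyloxy)-4-methoxyphenyl]-3-hydroxy-5,6,7-trimethoxychroman-4-one
Product: 17 (2R,3R)-2-[3,5-bis(benzyloxy)-4-methoxyphenyl]-3,5,6,7-tetramethoxychroman-4-one
Conditions: MeOTf, 2,6-di-tert-butyl-4-methylpyridine, CH2Cl2, 0 °C to rt
Reagents that add atoms: methyl trifluoromethanesulfonate (COS(=O)(=O)C(F)(F)F)
Why: O-alkylation with methyl triflate buffered by a hindered non-nucleophilic pyridine methylates the secondary alcohol without forming an enolate or alkoxide, so C3 does not epimerise and ring C does not open (non-basic Williamson-type methylation); both stereocentres are kept.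

Step 9
Reactants: 17 (2R,3R)-2-[3,5-bis(benzyloxy)-4-methoxyphenyl]-3,5,6,7-tetramethoxychroman-4-one
Product: 18 (2R,3R)-2-(3,5-dihydroxy-4-methoxyphenyl)-3,5,6,7-tetramethoxychroman-4-one (CNP0075603.1)
Conditions: H2 (1 atm), Pd/C (10%), EtOAc, rt
Reagents that add atoms: none
Why: Hydrogenolysis of the two aryl benzyl ethers over Pd/C under neutral conditions, where the aryl ketone and the cyclic benzylic C2–O bond react slowly at 1 atm; no stereocentre is touched.

## Compound list

1 | p-cresol (4-methylphenol) | Cc1ccc(O)cc1 | starting material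
2 | 2,6-dibromo-4-methylphenol | Cc1cc(Br)c(O)c(Br)c1 | intermediate
3 | 2,6-dibromo-4-(dibromomethyl)phenol | BrC(Br)c1cc(Br)c(O)c(Br)c1 | intermediate
4 | 3,5-dibromo-4-hydroxybenzaldehyde | O=Cc1cc(Br)c(O)c(Br)c1 | intermediate
5 | sodium 4-formyl-2,6-dimethoxyphenolate | [Na+].[O-]c1c(OC)cc(C=O)cc1OC | intermediate
6 | 3,4,5-trimethoxybenzaldehyde | COc1cc(C=O)cc(OC)c1OC | intermediate
7 | 3,4,5-trimethoxyphenyl formate | COc1cc(OC=O)cc(OC)c1OC | intermediate
8 | 3,4,5-trimethoxyphenol | COc1cc(O)cc(OC)c1OC | intermediate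
9 | acetoxyacetyl chloride | CC(=O)OCC(=O)Cl | starting material
10 | 3,4,5-trimethoxyphenyl acetoxyacetate | COc1cc(OC(=O)COC(C)=O)cc(OC)c1OC | intermediate
11 | 2-(2-hydroxy-4,5,6-trimethoxyphenyl)-2-oxoethyl acetate | COc1cc(O)c(C(=O)COC(C)=O)c(OC)c1OC | intermediate
12 | 2-hydroxy-1-(2-hydroxy-4,5,6-trimethoxyphenyl)ethan-1-one | COc1cc(O)c(C(=O)CO)c(OC)c1OC | intermediate
13 | cesium 2,6-bis(benzyloxy)-4-formylphenolate | [Cs+].[O-]c1c(OCc2ccccc2)cc(C=O)cc1OCc1ccccc1 | intermediate
14 | 3,5-bis(benzyloxy)-4-methoxybenzaldehyde | COc1c(OCc2ccccc2)cc(C=O)cc1OCc1ccccc1 | intermediate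
15 | rac-2-[3,5-bis(benzyloxy)-4-methoxyphenyl]-6,7,8-trimethoxy-1,3-benzodioxepin-5(4H)-one | COc1cc2OC(c3cc(OCc4ccccc4)c(OC)c(OCc4ccccc4)c3)OCC(=O)c2c(OC)c1OC | intermediate
16 | (2R,3R)-2-[3,5-bis(benzyloxy)-4-methoxyphenyl]-3-hydroxy-5,6,7-trimethoxychroman-4-one | COc1cc2c(c(OC)c1OC)C(=O)[C@H](O)[C@@H](c1cc(OCc3ccccc3)c(OC)c(OCc3ccccc3)c1)O2 | intermediate
17 | (2R,3R)-2-[3,5-bis(benzyloxy)-4-methoxyphenyl]-3,5,6,7-tetramethoxychroman-4-one | COc1cc2c(c(OC)c1OC)C(=O)[C@H](OC)[C@@H](c1cc(OCc3ccccc3)c(OC)c(OCc3ccccc3)c1)O2 | intermediate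
18 | (2R,3R)-2-(3,5-dihydroxy-4-methoxyphenyl)-3,5,6,7-tetramethoxychroman-4-one | COc1cc2c(c(OC)c1OC)C(=O)[C@H](OC)[C@@H](c1cc(O)c(OC)c(O)c1)O2 | target

## Step count and weak points

Total step count: 9.
Longest linear sequence: 8 steps (1, 2, 3, 4, 6, 7, 8, 9; p-cresol through ring A to the target).

The three steps most likely to fail:

**Step 7 (the proposed ring contraction).** The unknowns are whether the acid ionises the acetal toward the aryloxy oxocarbenium ion fast enough, whether enolisation keeps pace, and how well the catalyst controls the face. The fallback uses known chemistry, sets out from 8 (with 14) and comes back at 16. Phenol 8 is acylated with acetic acid (BF3·OEt2, 90 °C) to 1-(2-hydroxy-4,5,6-trimethoxyphenyl)ethan-1-one F1. The phenol is protected (MOMCl, NaH, DMF) to give 1-[2-(methoxymethoxy)-4,5,6-trimethoxyphenyl]ethan-1-one F2. Claisen–Schmidt condensation with 14 (KOH, EtOH) gives (E)-3-[3,5-bis(benzyloxy)-4-methoxyphenyl]-1-[2-(methoxymethoxy)-4,5,6-trimethoxyphenyl]prop-2-en-1-one F3. Juliá–Colonna epoxidation (poly-L-leucine, urea–H2O2, DBU, THF) gives [(2R,3S)-3-[3,5-bis(benzyloxy)-4-methoxyphenyl]oxiran-2-yl][2-(methoxymethoxy)-4,5,6-trimethoxyphenyl]methanone F4. HCl in MeOH–THF at 50 °C then removes the MOM group, and the freed phenol opens the epoxide at the benzylic carbon with inversion (6-endo) to give 16; the α-carbon keeps R and becomes C3, the β-carbon goes from S to R and becomes C2.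

**Step 6 (seven-membered mixed aryl/alkyl acetal).** Equilibrium acetalisation may stall at open-chain or oligomeric acetals. The fallback sets out from 12 and comes back at 15. Diol 12 is bis-silylated (TMSCl, Et3N, CH2Cl2) to 2-(trimethylsilyloxy)-1-[4,5,6-trimethoxy-2-(trimethylsilyloxy)phenyl]ethan-1-one F5. This is condensed with 14 under kinetic Noyori conditions (TMSOTf 5 mol%, CH2Cl2, −78 °C), where silyl transfer rather than water removal drives ring closure to 15.

**Step 5 (copper benzyloxylation in the presence of the aldehyde, then methylation in the same pot).** Hydrodebromination or hydride transfer from the benzyl alkoxide may compete. The fallback sets out from 4 and comes back at 14. Methylation of 4 (MeI, K2CO3, DMF) gives 3,5-dibromo-4-methoxybenzaldehyde F6. The aldehyde is masked (HC(OMe)3, TsOH cat., MeOH) as 1,3-dibromo-5-(dimethoxymethyl)-2-methoxybenzene F7. Palladium-catalysed C–O coupling with benzyl alcohol (Pd2(dba)3, tBuBrettPhos, Cs2CO3, PhMe, 90 °C) gives 1,3-bis(benzyloxy)-5-(dimethoxymethyl)-2-methoxybenzene F8. Aqueous HCl in THF then releases 14.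

## Further compounds

F1 | step 7 | 1-(2-hydroxy-4,5,6-trimethoxyphenyl)ethan-1-one | COc1cc(O)c(C(C)=O)c(OC)c1OC
F2 | step 7 | 1-[2-(methoxymethoxy)-4,5,6-trimethoxyphenyl]ethan-1-one | COCOc1cc(OC)c(OC)c(OC)c1C(C)=O
F3 | step 7 | (E)-3-[3,5-bis(benzyloxy)-4-methoxyphenyl]-1-[2-(methoxymethoxy)-4,5,6-trimethoxyphenyl]prop-2-en-1-one | COCOc1cc(OC)c(OC)c(OC)c1C(=O)/C=C/c1cc(OCc2ccccc2)c(OC)c(OCc2ccccc2)c1
F4 | step 7 | [(2R,3S)-3-[3,5-bis(benzyloxy)-4-methoxyphenyl]oxiran-2-yl][2-(methoxymethoxy)-4,5,6-trimethoxyphenyl]methanone | COCOc1cc(OC)c(OC)c(OC)c1C(=O)[C@@H]2O[C@H]2c3cc(OCc4ccccc4)c(OC)c(OCc4ccccc4)c3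
F5 | step 6 | 2-(trimethylsilyloxy)-1-[4,5,6-trimethoxy-2-(trimethylsilyloxy)phenyl]ethan-1-one | COc1cc(O[Si](C)(C)C)c(C(=O)CO[Si](C)(C)C)c(OC)c1OC
F6 | step 5 | 3,5-dibromo-4-methoxybenzaldehyde | COc1c(Br)cc(C=O)cc1Br
F7 | step 5 | 1,3-dibromo-5-(dimethoxymethyl)-2-methoxybenzene | COc1c(Br)cc(C(OC)OC)cc1Br
F8 | step 5 | 1,3-bis(benzyloxy)-5-(dimethoxymethyl)-2-methoxybenzene | COc1c(OCc2ccccc2)cc(C(OC)OC)cc1OCc1ccccc1
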